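The easy step comes first: read the hottest earlier run at its last reading.

| flask | substrate | reagent | free catalyst | temperature | remark | time |
|---|---|---|---|---|---|---|
| midnight | 0.020 M | 0.024 M | 0.34 mM | 95 °C | run made earlier |  |
| autumn | 0.020 M | 0.024 M | 0.75 mM | 128 °C | run made earlier |  |
| winter | 0.030 M | 0.024 M | 0.50 mM | 95 °C | run made earlier |  |
| north-east | 0.020 M | 0.0240 M | 0.50 mM | 110 °C |  | 25 h |
| south | 0.020 M | 0.0240 M | 0.50 mM | 80 °C |  | 25 h |
| north-west | 0.020 M | 0.0240 M | 0.50 mM | 140 °C |  | 25 h |
| east | 0.020 M | 0.0240 M | 0.50 mM |  | at 80 °C until 8.0 h, from then on at 140 °C | 25 h |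

- midnight (time / h: product / %, substrate / %): 3.00: 2.8, 98.0; 8.00: 8.4, 91.6; 15.0: 14.7, 84.7; 20.0: 19.0, 80.8; 30.0: 27.1, 71.4
- autumn (time / h: product / %, substrate / %): 0.500: 2.6, 97.4; 1.00: 4.5, 95.5; 1.50: 7.1, 93.0; 3.00: 13.7, 87.1; 6.00: 25.0, 75.0
- winter (time / h: product / %, substrate / %): 3.00: 4.0, 97.0; 8.00: 10.1, 90.0; 15.0: 18.7, 81.1; 20.0: 23.8, 75.4; 30.0: 33.5, 65.0

(standard deviation of a reading: 0.5 percentage points)

* the flask that comes out highest in amount of product, in percent of the substrate charged, or "all alike" when all lie within 1.5 percentage points (north-east / south / north-west / east / all alike)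
* product at the end, in percent of the substrate charged, north-east
* product at the end, in percent of the substrate charged, south
* product at the end, in percent of the substrate charged, north-west
* product at the end, in percent of the substrate charged, east



At 6.00 h the autumn run holds product 25.0% and substrate 75.0%, which sum to 100%. So substrate lost is read as product made. Take the loss as pseudo-first-order in substrate, with the remaining fraction e^(−E). Here E = κct, where c is the free catalyst charged, t the time, and κ the hot exposure constant, the logarithm of charged over remaining substrate per unit of catalyst and time. Autumn reads κ = 63.9 L mol⁻¹ h⁻¹.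

But κ is not constant across the runs. The midnight run at 95 °C reads 33.0 L mol⁻¹ h⁻¹, and the winter run, at the same temperature with more substrate and more free catalyst, reads 28.7 L mol⁻¹ h⁻¹. Two estimates then frame north-west. With κ held at its autumn reading, the reckoning gives 55.0%. If log κ keeps rising evenly with degrees from midnight through autumn, κ reaches 81.3 L mol⁻¹ h⁻¹ and the reckoning gives 63.8%.

The same even rise puts north-east near 42.7%. East stays at 80 °C until 8.0 h, so its hot leg lasts 17.0 h, which at the same two values of κ gives 41.9% to 49.9%, the cold hours not counted. So north-west is reckoned to lead.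

The forecast names north-west, with 43% for north-east, 19% for south, 72% for north-west and 60% for east, on the ground that “Each run fits first order in substrate”, and its north-west figure stands above the range reckoned here.

North-west gives 59.4%, inside that range, and comes out highest; north-east gives 44.5%, south 17.5% and east 49.1%. Moved one at a time by the same factor, temperature not being tried, the settings of north-west rank time (9.3 points), then free catalyst (9.3 points), then substrate (0.79 points), then reagent (0.13 points); time and free catalyst stand equal, as they do in E. Read back from north-west, κ is 72.1 L mol⁻¹ h⁻¹, a factor of 1.13 above the autumn reading; the two flasks differ in temperature, free catalyst and time.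

    reagent + free catalyst → catalyst intermediate A (k = 140 L mol⁻¹ h⁻¹, Ea = 82.0 kJ mol⁻¹)
    catalyst intermediate A ⇌ catalyst intermediate B (K = 70.0, k = 9.10 h⁻¹, Ea = 95.0 kJ mol⁻¹, ΔH = 0 kJ mol⁻¹)
    substrate + catalyst intermediate B ⇌ catalyst intermediate C (K = 41.0 L mol⁻¹, k = 190 L mol⁻¹ h⁻¹, Ea = 75.0 kJ mol⁻¹, ΔH = −83.0 kJ mol⁻¹)
    catalyst intermediate C ⇌ by-product + catalyst intermediate D (K = 0.0380 M, k = 0.970 h⁻¹, Ea = 97.0 kJ mol⁻¹, ΔH = −19.0 kJ mol⁻¹)
    catalyst intermediate D → free catalyst + product (k = 3.70 h⁻¹, Ea = 112 kJ mol⁻¹)
    2 catalyst intermediate A ⇌ resting dimer, settled at all times (K = 680 L mol⁻¹, ΔH = −59.0 kJ mol⁻¹)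
    (constants at 80 °C)

A neighbour of east holds 0.0020 M of free catalyst. The autumn κ over its hot leg gives 88.6%, and the computed flask gives 92.4%.

The data are simulated for an exercise, and the scatter is random.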